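Substrate and product do not add up to the charge in these runs, and booking the gap as scatter is the trap.

| flask | substrate | free catalyst | remark | time |
|---|---|---|---|---|
| Friday's | 1.4 mM | 4.7 mol% | run made earlier |  |
| Thursday's | 2.2 mM | 4.7 mol% | run made earlier |  |
| Sunday's | 1 mM | 9.4 mol% | run made earlier |  |
| delta | 1.0 mM | 4.7 mol% |  | 3.0 min |
| epsilon | 1.0 mM | 4.7 mol% |  | 1.0 min |

- Friday's (time / min: product / %, substrate / %): 0.333: 12.8, 80.4; 0.667: 23.7, 70.3; 1.00: 30.3, 62.7; 1.33: 35.8, 56.0; 1.50: 38.8, 54.0; 2.00: 43.3, 48.4; 2.50: 48.4, 44.2
- Thursday's (time / min: product / %, substrate / %): 0.333: 14.0, 80.0; 0.667: 21.3, 71.3; 1.00: 24.7, 66.5; 1.33: 29.1, 63.4; 1.50: 29.6, 62.5; 2.00: 31.6, 59.5; 2.50: 32.3, 58.2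
- Sunday's (time / min: product / %, substrate / %): 0.200: 16.0, 76.2; 0.333: 25.0, 66.9; 0.667: 44.2, 46.4; 1.33: 70.5, 21.1; 2.50: 88.9, 3.9

(each reading ± 0.5 percentage points)



* which one finishes higher in amount of product, in percent of the substrate charged ("neither" within 2 percentage points) (delta / epsilon / neither)
* amount of product at the end, in percent of the substrate charged, delta
* amount of product at the end, in percent of the substrate charged, epsilon

So I kept a ledger of the substrate, which is the limiting reagent, with three entries: left, product, held on catalyst. Thursday's last reading held 9.50%, or 2.02 substrates per catalyst charged. That flask had nearly stopped, with substrate at 59.5% and then 58.2%. I read this as catalyst lost as spent catalyst, holding two substrates each. Sunday's last reading, at twice the loading, held 0.766 per catalyst.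

I assumed that loss per product grows with substrate. Integrated, the spent amount is the drop in squared substrate concentration, divided by 2 times one constant. Thursday's books, with the catalyst charge counted as spent and started after each catalyst bound one substrate, gave 13.3 mM. This is the spending concentration, the substrate level at which one catalyst is lost per product made, a kind of selectivity factor.

For delta and epsilon, the same flask stopped at different times, the rule left 27.5% of the catalyst unspent when substrate reached zero. Sunday's readings, scaled by loading, gave a first-order rate constant of 0.548 min⁻¹ for delta and epsilon. Integrating the first-order loss with the falling live share gave substrate 37.8% for delta and 63.1% for epsilon. After the held entry, product came to 54.6% and 30.3%.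

The forecast chose delta with 63% and 34%, both higher than mine, and said “Delta clearly finishes higher, simply from its longer time”.

The flasks gave 59.9% in delta and 31.7% in epsilon.

    substrate + free catalyst ⇌ catalyst intermediate A (K = 1510 M⁻¹, k = 1710 M⁻¹ s⁻¹)
    catalyst intermediate A ⇌ catalyst intermediate B (K = 1.37, k = 1.29 s⁻¹)
    catalyst intermediate B → free catalyst + product (k = 0.549 s⁻¹)
    substrate + catalyst intermediate A → spent catalyst (k = 38.9 M⁻¹ s⁻¹)

In delta at 3.00 min, the first binding relaxed with half-life 0.404 s, far shorter than the 1.55 min of the slowest mode. Catalyst intermediate A stood near balance there, made over used 0.988. At delta's 33% substrate, the spending concentration gives 63.7% of the catalyst spent, and delta holds 67.9%. In a neighbour of delta charged with 1.7 mM of substrate at the same loading, it puts the stop at substrate 41.4%. That neighbour shows 48% substrate, 92.8% of its catalyst spent and 43.5% product at 3.00 min.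

The earlier runs and the new flask come from a simulation on assumed constants; noise was put on by code.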